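**Plan**
- Retrosynthesis: the three oxygen substituents of ring B are adjusted last (MOM off, TIPS to acetyl, OH to OMe). Before that, the ArCH2CH2–C(aryl) bond and the neighbouring aryl C–O bond are cut in one operation, giving a phenethyllithium (ring A) and a 3,4-dioxygenated benzyne (ring B). In ring A the prenyl–aryl bond is cut.
- Enabling feature: ring B is a 1-alkyl-2,3,4-trioxygenated benzene. The alkylated carbon C1 and the methoxylated carbon C2 are neighbours and C3 carries oxygen, so C1/C2 can be the two carbons of an aryne whose C3–OMOM group decides where each partner adds.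
- Forward order: ring A is prenylated between its two OMe groups by directed lithiation and converted to the primary iodide. The chloroarene aryne precursor is made from 4-chloro-2-hydroxybenzaldehyde (MOM, Baeyer–Villiger, TIPS). The aryne step then joins the fragments and installs the C2 oxygen, followed by O-methylation, TIPS-to-acetate exchange and MOM removal.
- Stereochemistry: the target has no stereocentre, and its only C=C bond carries two identical methyl groups, so nothing has to be controlled.

Key step: step 8

Assumption: 2-(3,5-dimethoxyphenyl)ethan-1-ol (1) and 4-chloro-2-hydroxybenzaldehyde (7) are taken to be catalogue compounds.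

**Route**

Step 1
Reactants: 1 2-(3,5-dimethoxyphenyl)ethan-1-ol
Product: 2 tert-butyl[2-(3,5-dimethoxyphenyl)ethoxy]dimethylsilane
Conditions: TBSCl, imidazole, DMF, rt
Reagents that add atoms: tert-butyldimethylsilyl chloride (TBSCl), CC(C)(C)[Si](C)(C)Cl
Why: Standard silyl ether protection of a primary alcohol, so that the following metalation meets neither an acidic proton nor a directing alkoxide.

Step 2
Reactants: 2 tert-butyl[2-(3,5-dimethoxyphenyl)ethoxy]dimethylsilane
Product: 4 tert-butyl{2-[3,5-dimethoxy-4-(3-methylbut-2-en-1-yl)phenyl]ethoxy}dimethylsilane, via aryllithium 3 (not isolated)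
Conditions: n-BuLi, TMEDA, THF, 0 °C; then CuBr·SMe2 (10 mol %), prenyl bromide, −78 °C → rt
Reagents that add atoms: 1-bromo-3-methylbut-2-ene (prenyl bromide), CC(C)=CCBr; n-butyllithium, [Li]CCCC (lithium of intermediate 3 only)
Why: Directed ortho-metalation of a 1,3-dimethoxyarene should occur at the carbon flanked by both methoxy groups, and copper-assisted SN2 alkylation of aryllithium 3 with prenyl bromide should place the prenyl group there.

Step 3
Reactants: 4 tert-butyl{2-[3,5-dimethoxy-4-(3-methylbut-2-en-1-yl)phenyl]ethoxy}dimethylsilane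
Product: 5 2-[3,5-dimethoxy-4-(3-methylbut-2-en-1-yl)phenyl]ethan-1-ol
Conditions: CSA (10 mol %), MeOH, 0 °C → rt
Reagents that add atoms: none
Why: Acid-catalysed methanolysis should cleave the primary TBS ether under conditions too mild to protonate the trisubstituted alkene.

Step 4
Reactants: 5 2-[3,5-dimethoxy-4-(3-methylbut-2-en-1-yl)phenyl]ethan-1-ol
Product: 6 5-(2-iodoethyl)-1,3-dimethoxy-2-(3-methylbut-2-en-1-yl)benzene
Conditions: PPh3, I2, imidazole, CH2Cl2, 0 °C → rt
Reagents that add atoms: iodine, II
Why: Appel-type iodination should convert the primary alcohol into the iodide by SN2 displacement of the alkoxyphosphonium ion under neutral conditions that the prenyl group tolerates.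

Step 5
Reactants: 7 4-chloro-2-hydroxybenzaldehyde
Product: 8 4-chloro-2-(methoxymethoxy)benzaldehyde
Conditions: MOMCl, iPr2NEt, CH2Cl2, 0 °C → rt
Reagents that add atoms: chloromethyl methyl ether (MOMCl), COCCl
Why: MOM ether formation by O-alkylation of the phenol installs an acetal that later directs the lithiation, polarises the aryne and can be removed with mild acid.

Step 6
Reactants: 8 4-chloro-2-(methoxymethoxy)benzaldehyde
Product: 10 4-chloro-2-(methoxymethoxy)phenol, via aryl formate 9 (not isolated)
Conditions: mCPBA, CH2Cl2, rt; aq NaHCO3 wash; then K2CO3 (cat.), MeOH, 0 °C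
Reagents that add atoms: 3-chloroperbenzoic acid (mCPBA), OOC(=O)c1cccc(Cl)c1
Why: Baeyer–Villiger oxidation of an o-alkoxybenzaldehyde should proceed with aryl migration to formate 9 (Dakin-type), and methanolysis frees the phenol para to chlorine, which fixes the positions of the two differentiated oxygens without ambiguity.

Step 7
Reactants: 10 4-chloro-2-(methoxymethoxy)phenol
Product: 11 [4-chloro-2-(methoxymethoxy)phenoxy]tri(propan-2-yl)silane
Conditions: TIPSCl, imidazole, DMF, rt
Reagents that add atoms: triisopropylsilyl chloride (TIPSCl), CC(C)[Si](Cl)(C(C)C)C(C)C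
Why: Silylation gives a bulky aryl silyl ether that should tolerate organolithiums at low temperature and is orthogonal to the MOM group.

Step 8
Reactants: 6 5-(2-iodoethyl)-1,3-dimethoxy-2-(3-methylbut-2-en-1-yl)benzene; 11 [4-chloro-2-(methoxymethoxy)phenoxy]tri(propan-2-yl)silane
Product: 17 6-{2-[3,5-dimethoxy-4-(3-methylbut-2-en-1-yl)phenyl]ethyl}-2-(methoxymethoxy)-3-{[tri(propan-2-yl)silyl]oxy}phenol, via alkyllithium 12 (not isolated), via chloroaryllithium 13 (not isolated), via aryne 14 (not isolated), via adduct aryllithium 15 (not isolated), via dimethyl arylboronate 16 (not isolated)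
Conditions: 6 (1.3 equiv), t-BuLi (2.0 equiv per 6), Et2O/pentane, −78 °C; separately 11, s-BuLi, THF, −78 °C; 12 added to 13, −78 → −20 °C; B(OMe)3, −78 °C → rt; 30% H2O2, aq NaHCO3, 0 °C → rt
Reagents that add atoms: hydrogen peroxide, OO (the new phenol oxygen of 17); trimethyl borate, COB(OC)OC (boron and methoxy groups of intermediate 16 only); tert-butyllithium, [Li]C(C)(C)C (lithium of intermediates 12 and 15 only); sec-butyllithium, [Li]C(C)CC (lithium of intermediate 13 only)
Why: s-BuLi removes the ring proton of 11 that lies between Cl and OMOM (13), warming expels LiCl to give the 3,4-dioxygenated benzyne 14, the primary alkyllithium 12 adds across the strained triple bond to give aryllithium 15, and this is borylated (16) and oxidised with 1,2-migration of the aryl group from boron to oxygen to give phenol 17. The closest known reaction type is the tandem carbolithiation–electrophile trapping of 3-alkoxybenzynes generated from 3-haloaryl ethers (aryne three-component coupling). No ring is closed and no stereocentre is formed. The step needs regioselective addition, which the OMOM oxygen beside the triple bond should secure: its inductive pull distorts the aryne so that the remote carbon is the electrophilic one, and the carbanion develops next to oxygen, where it is stabilised inductively and by chelation to the MOM group, so carbon goes to the former C–Cl carbon and oxygen to its neighbour. It also needs 12 to outrun the hindered aryllithiums 13 and 15 as the nucleophile, which its higher nucleophilicity, small size and slight excess should secure; the OTIPS, MOM and prenyl groups should be inert at these temperatures.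

Step 9
Reactants: 17 6-{2-[3,5-dimethoxy-4-(3-methylbut-2-en-1-yl)phenyl]ethyl}-2-(methoxymethoxy)-3-{[tri(propan-2-yl)silyl]oxy}phenol
Product: 18 {4-{2-[3,5-dimethoxy-4-(3-methylbut-2-en-1-yl)phenyl]ethyl}-3-methoxy-2-(methoxymethoxy)phenoxy}tri(propan-2-yl)silane
Conditions: MeI, K2CO3, acetone, 50 °C
Reagents that add atoms: iodomethane, CI
Why: Williamson O-methylation of the only free phenol; K2CO3 in acetone should leave the aryl TIPS ether and the MOM acetal intact.

Step 10
Reactants: 18 {4-{2-[3,5-dimethoxy-4-(3-methylbut-2-en-1-yl)phenyl]ethyl}-3-methoxy-2-(methoxymethoxy)phenoxy}tri(propan-2-yl)silane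
Product: 20 4-{2-[3,5-dimethoxy-4-(3-methylbut-2-en-1-yl)phenyl]ethyl}-3-methoxy-2-(methoxymethoxy)phenyl acetate, via tetrabutylammonium phenoxide 19 (not isolated)
Conditions: TBAF (1.1 equiv), THF, 0 °C; then Ac2O (3 equiv), 0 °C → rt
Reagents that add atoms: acetic anhydride, CC(=O)OC(C)=O; tetrabutylammonium fluoride, CCCC[N+](CCCC)(CCCC)CCCC.[F-] (cation of intermediate 19 only)
Why: Fluoride should cleave the aryl Si–O bond and phenoxide 19 is acylated in the same flask (one-pot desilylation–acetylation), so that only the oxygen para to the side chain receives the acetyl group.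

Step 11
Reactants: 20 4-{2-[3,5-dimethoxy-4-(3-methylbut-2-en-1-yl)phenyl]ethyl}-3-methoxy-2-(methoxymethoxy)phenyl acetate
Product: 21 4-{2-[3,5-dimethoxy-4-(3-methylbut-2-en-1-yl)phenyl]ethyl}-2-hydroxy-3-methoxyphenyl acetate
Conditions: NaHSO4·SiO2, CH2Cl2, rt
Reagents that add atoms: none
Why: Silica-supported NaHSO4 should hydrolyse the phenolic MOM acetal under heterogeneous, non-nucleophilic acid conditions that neither transesterify the aryl acetate nor set off the base-mediated acetyl migration to the neighbouring phenol.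

**Compound list**

1 | 2-(3,5-dimethoxyphenyl)ethan-1-ol | COc1cc(CCO)cc(OC)c1 | starting material
2 | tert-butyl[2-(3,5-dimethoxyphenyl)ethoxy]dimethylsilane | COc1cc(CCO[Si](C)(C)C(C)(C)C)cc(OC)c1 | intermediate
3 | [4-(2-{[tert-butyl(dimethyl)silyl]oxy}ethyl)-2,6-dimethoxyphenyl]lithium | [Li]c1c(OC)cc(CCO[Si](C)(C)C(C)(C)C)cc1OC | intermediate
4 | tert-butyl{2-[3,5-dimethoxy-4-(3-methylbut-2-en-1-yl)phenyl]ethoxy}dimethylsilane | COc1cc(CCO[Si](C)(C)C(C)(C)C)cc(OC)c1CC=C(C)C | intermediate
5 | 2-[3,5-dimethoxy-4-(3-methylbut-2-en-1-yl)phenyl]ethan-1-ol | COc1cc(CCO)cc(OC)c1CC=C(C)C | intermediate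
6 | 5-(2-iodoethyl)-1,3-dimethoxy-2-(3-methylbut-2-en-1-yl)benzene | COc1cc(CCI)cc(OC)c1CC=C(C)C | intermediate
7 | 4-chloro-2-hydroxybenzaldehyde | O=Cc1ccc(Cl)cc1O | starting material
8 | 4-chloro-2-(methoxymethoxy)benzaldehyde | COCOc1cc(Cl)ccc1C=O | intermediate
9 | 4-chloro-2-(methoxymethoxy)phenyl formate | COCOc1cc(Cl)ccc1OC=O | intermediate
10 | 4-chloro-2-(methoxymethoxy)phenol | COCOc1cc(Cl)ccc1O | intermediate
11 | [4-chloro-2-(methoxymethoxy)phenoxy]tri(propan-2-yl)silane | COCOc1cc(Cl)ccc1O[Si](C(C)C)(C(C)C)C(C)C | intermediate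
12 | {2-[3,5-dimethoxy-4-(3-methylbut-2-en-1-yl)phenyl]ethyl}lithium | [Li]CCc1cc(OC)c(CC=C(C)C)c(OC)c1 | intermediate
13 | [6-chloro-2-(methoxymethoxy)-3-{[tri(propan-2-yl)silyl]oxy}phenyl]lithium | COCOc1c([Li])c(Cl)ccc1O[Si](C(C)C)(C(C)C)C(C)C | intermediate
14 | 3-(methoxymethoxy)-4-{[tri(propan-2-yl)silyl]oxy}benzyne (1,2-didehydrobenzene) | COCOC1=C(O[Si](C(C)C)(C(C)C)C(C)C)C=CC#C1 | intermediate
15 | [6-{2-[3,5-dimethoxy-4-(3-methylbut-2-en-1-yl)phenyl]ethyl}-2-(methoxymethoxy)-3-{[tri(propan-2-yl)silyl]oxy}phenyl]lithium | COCOc1c([Li])c(CCc2cc(OC)c(CC=C(C)C)c(OC)c2)ccc1O[Si](C(C)C)(C(C)C)C(C)C | intermediate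
16 | dimethyl [6-{2-[3,5-dimethoxy-4-(3-methylbut-2-en-1-yl)phenyl]ethyl}-2-(methoxymethoxy)-3-{[tri(propan-2-yl)silyl]oxy}phenyl]boronate | COCOc1c(B(OC)OC)c(CCc2cc(OC)c(CC=C(C)C)c(OC)c2)ccc1O[Si](C(C)C)(C(C)C)C(C)C | intermediate
17 | 6-{2-[3,5-dimethoxy-4-(3-methylbut-2-en-1-yl)phenyl]ethyl}-2-(methoxymethoxy)-3-{[tri(propan-2-yl)silyl]oxy}phenol | COCOc1c(O)c(CCc2cc(OC)c(CC=C(C)C)c(OC)c2)ccc1O[Si](C(C)C)(C(C)C)C(C)C | intermediate
18 | {4-{2-[3,5-dimethoxy-4-(3-methylbut-2-en-1-yl)phenyl]ethyl}-3-methoxy-2-(methoxymethoxy)phenoxy}tri(propan-2-yl)silane | COCOc1c(OC)c(CCc2cc(OC)c(CC=C(C)C)c(OC)c2)ccc1O[Si](C(C)C)(C(C)C)C(C)C | intermediate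
19 | tetrabutylammonium 4-{2-[3,5-dimethoxy-4-(3-methylbut-2-en-1-yl)phenyl]ethyl}-3-methoxy-2-(methoxymethoxy)phenolate | COCOc1c(OC)c(CCc2cc(OC)c(CC=C(C)C)c(OC)c2)ccc1[O-].CCCC[N+](CCCC)(CCCC)CCCC | intermediate
20 | 4-{2-[3,5-dimethoxy-4-(3-methylbut-2-en-1-yl)phenyl]ethyl}-3-methoxy-2-(methoxymethoxy)phenyl acetate | COCOc1c(OC)c(CCc2cc(OC)c(CC=C(C)C)c(OC)c2)ccc1OC(C)=O | intermediate
21 | 4-{2-[3,5-dimethoxy-4-(3-methylbut-2-en-1-yl)phenyl]ethyl}-2-hydroxy-3-methoxyphenyl acetate | COc1cc(CCc2ccc(OC(C)=O)c(O)c2OC)cc(OC)c1CC=C(C)C | target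

**Summary**

Total step count: 11. Longest linear sequence: 8 steps (steps 1–4, then 8–11); the ring B branch (steps 5–7) converges at step 8.

Steps most likely to fail, with fallbacks:

1. Step 8. The aryne may be consumed by addition of the aryllithiums 13 or 15 (biaryl formation) before the alkyllithium captures it, or chloride elimination and carbolithiation may fall out of step so that the alkyllithium decays first. The fallback makes the same C–C bond by cross-coupling and brings in the oxygen afterwards. It sets out from 6 and 11. Iodide 6 would be converted with zinc dust and LiCl in THF into {2-[3,5-dimethoxy-4-(3-methylbut-2-en-1-yl)phenyl]ethyl}zinc iodide F1. F1 would be coupled with aryl chloride 11 under Pd-PEPPSI-IPr catalysis (Negishi coupling) to give {4-{2-[3,5-dimethoxy-4-(3-methylbut-2-en-1-yl)phenyl]ethyl}-2-(methoxymethoxy)phenoxy}tri(propan-2-yl)silane F2. MOM-directed ortho-lithiation of F2 (s-BuLi, TMEDA, THF, −78 °C) can only occur at the one free position beside OMOM and should give aryllithium 15. The fallback rejoins the route there, and borylation and oxidation lead to 17 as in step 8.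

2. Step 11. Under the acidic conditions the acetyl group may migrate to the newly freed neighbouring phenol oxygen or be lost, or the prenyl double bond may be attacked. The fallback gives up protecting-group orthogonality and relies on steric differentiation of the two phenols. It sets out from 18. TBAF buffered with AcOH would give 4-{2-[3,5-dimethoxy-4-(3-methylbut-2-en-1-yl)phenyl]ethyl}-3-methoxy-2-(methoxymethoxy)phenol F3. Dilute HCl in MeOH, with no ester yet present, would remove the MOM group to give 4-{2-[3,5-dimethoxy-4-(3-methylbut-2-en-1-yl)phenyl]ethyl}-3-methoxybenzene-1,2-diol F4. Kinetic mono-acetylation of F4 with one equivalent of acetyl chloride and 2,4,6-collidine in CH2Cl2 at −78 °C should favour the less hindered hydroxyl para to the side chain over the one flanked by OMe and OH, and returns to the route at 21.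

3. Step 2. The aryl nucleophile may attack prenyl bromide at its tertiary end (SN2′), giving the 1,1-dimethylallyl isomer, or the alkylation may be incomplete. The fallback sets out from 2. Aryllithium 3, generated as before, would be alkylated with allyl bromide, for which SN2 and SN2′ attack give the same product, to give tert-butyl{2-[3,5-dimethoxy-4-(prop-2-en-1-yl)phenyl]ethoxy}dimethylsilane F5. Olefin cross-metathesis of F5 with excess 2-methylbut-2-ene (Grubbs second-generation catalyst, CH2Cl2, 40 °C) should turn the allyl group into the prenyl group and returns to the route at 4.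

**Further compounds**

F1 | step 8 | {2-[3,5-dimethoxy-4-(3-methylbut-2-en-1-yl)phenyl]ethyl}zinc iodide | I[Zn]CCc1cc(OC)c(CC=C(C)C)c(OC)c1
F2 | step 8 | {4-{2-[3,5-dimethoxy-4-(3-methylbut-2-en-1-yl)phenyl]ethyl}-2-(methoxymethoxy)phenoxy}tri(propan-2-yl)silane | COCOc1cc(CCc2cc(OC)c(CC=C(C)C)c(OC)c2)ccc1O[Si](C(C)C)(C(C)C)C(C)C
F3 | step 11 | 4-{2-[3,5-dimethoxy-4-(3-methylbut-2-en-1-yl)phenyl]ethyl}-3-methoxy-2-(methoxymethoxy)phenol | COCOc1c(OC)c(CCc2cc(OC)c(CC=C(C)C)c(OC)c2)ccc1O
F4 | step 11 | 4-{2-[3,5-dimethoxy-4-(3-methylbut-2-en-1-yl)phenyl]ethyl}-3-methoxybenzene-1,2-diol | COc1c(CCc2cc(OC)c(CC=C(C)C)c(OC)c2)ccc(O)c1O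
F5 | step 2 | tert-butyl{2-[3,5-dimethoxy-4-(prop-2-en-1-yl)phenyl]ethoxy}dimethylsilane | COc1cc(CCO[Si](C)(C)C(C)(C)C)cc(OC)c1CC=C
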